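The fusion bond C3a–C8a is an aldol bond (tertiary alcohol β to a C8 carbonyl), so both rings unfold to a ten-membered 1,6-diketone. That ring is the oxy-Cope ring-expansion product of a 1,2-dialkenylcyclohex-3-ene-1,2-diol, and the σ-bond made by the [3,3] shift is the cyclopentane CH2–CH2 bond C1–C2. The key step thus forms C1–C2 (ten-membered ring), then C3a–C8a (five- and seven-membered rings) and the stereocentres C3, C3a, C8a in one operation. The precursor's carbinol centres are erased, so the ketol is racemic; a catalyst-controlled reduction resolves it and sets C8; acylation finishes.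

Key step: step 5

Remark: atoms carry the azulene numbering of the target (C1, C2 cyclopentane CH2; C3 CH–i-Pr; C3a C–OH; C6 C–CH3; C8 CH–O; C8a C–CH3). Compounds 3 to 13 are racemates; where a racemate has more than one stereocentre, its SMILES shows the enantiomer that leads on to the target. Compounds 4, 7 and 15 are taken as purchased.

Step 1
Reactants: 1 3-methylcyclohex-2-en-1-one
Product: 3 6-hydroxy-3-methylcyclohex-2-en-1-one (racemate), via sodium cross-conjugated dienolate 2 (not isolated)
Conditions: NaN(SiMe3)2, THF, −78 °C; 2-(phenylsulfonyl)-3-phenyloxaziridine, −78 °C; AcOH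
Reagents that add atoms: 2-(phenylsulfonyl)-3-phenyloxaziridine, O=S(=O)(c1ccccc1)N1OC1c1ccccc1
Why: Kinetic deprotonation at the α'-carbon gives the cross-conjugated dienolate, which takes up electrophilic oxygen from the N-sulfonyloxaziridine (enolate hydroxylation); the new stereocentre is not controlled and is oxidised away in step 3.

Step 2
Reactants: 3 6-hydroxy-3-methylcyclohex-2-en-1-one; 4 isopropenylmagnesium bromide, CH2=C(CH3)MgBr
Product: 5 4-methyl-2-(prop-1-en-2-yl)cyclohex-3-ene-1,2-diol (racemic mixture of cis and trans diols)
Conditions: 4 (3 equiv), THF, −78 → 0 °C; H2O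
Reagents that add atoms: none
Why: Grignard 1,2-addition to the enone carbonyl after one equivalent of 4 has formed the magnesium alkoxide (the β-methyl group disfavours conjugate addition); the tertiary carbinol centre forms as a mixture, which is of no consequence because the neighbouring centre is oxidised in step 3 and this one is destroyed in step 5.

Step 3
Reactants: 5 4-methyl-2-(prop-1-en-2-yl)cyclohex-3-ene-1,2-diol
Product: 6 2-hydroxy-4-methyl-2-(prop-1-en-2-yl)cyclohex-3-en-1-one (racemate)
Conditions: 2-iodoxybenzoic acid (IBX), DMSO, 25 °C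
Reagents that add atoms: none
Why: IBX oxidation converts the secondary hydroxyl of a 1,2-diol into the α-hydroxy ketone without glycol cleavage and should leave the acid-sensitive tertiary bis-allylic alcohol untouched at room temperature; no stereocentre is formed.

Step 4
Reactants: 6 2-hydroxy-4-methyl-2-(prop-1-en-2-yl)cyclohex-3-en-1-one; 7 2-bromo-3-methylbut-1-ene
Product: 9 rac-(1R,2R)-4-methyl-1-(3-methylbut-1-en-2-yl)-2-(prop-1-en-2-yl)cyclohex-3-ene-1,2-diol (trans-diol), via (3-methylbut-1-en-2-yl)magnesium bromide 8 (not isolated)
Conditions: 7, Mg, THF, 50 °C; then 6, CeCl3, THF, −78 → 0 °C (3 equiv of 8); H2O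
Reagents that add atoms: none
Why: Chelation-controlled Grignard addition (CeCl3 lowers the basicity and suppresses enolisation; one equivalent of 8 is used up by the hydroxyl group) should occur on the carbonyl face opposite the pseudo-axial isopropenyl group of the metal-bridged α-alkoxide and give the trans-dialkenyl diol; both carbinol centres are erased in step 5, so any cis-diol can be carried along.

Step 5
Reactants: 9 rac-(1R,2R)-4-methyl-1-(3-methylbut-1-en-2-yl)-2-(prop-1-en-2-yl)cyclohex-3-ene-1,2-diol
Product: 13 rac-(3R,3aS,8aS)-3a-hydroxy-6,8a-dimethyl-3-(propan-2-yl)-2,3,3a,4,5,8a-hexahydroazulen-8(1H)-one (cis-fused ketol; angular OH and CH3 cis, isopropyl cis to both), via dipotassium diolate 10 (not isolated), via ten-membered dipotassium bis-enolate 11 (not isolated), via ten-membered potassium keto-enolate 12 (not isolated)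
Conditions: KH (2.5 equiv), 18-crown-6 (2.5 equiv), THF, 0 → 25 °C; then t-BuOH (1.0 equiv), −78 → −20 °C; AcOH, −78 °C
Reagents that add atoms: none
Why: Double deprotonation gives diolate 10, whose two alkenyl groups undergo an alkoxide-accelerated [3,3] sigmatropic shift through a chair transition state that cleaves the ring bond between the two carbinol carbons and joins the two terminal methylene carbons (C1–C2), expanding the cyclohexene to the ten-membered bis-enolate 11; t-BuOH then protonates the more basic, non-conjugated enolate at C3, and the remaining cross-conjugated dienolate of 12 attacks the new C3a ketone across the ring. The closest known reaction types are the dianionic oxy-Cope/transannular aldol cascades of 1,2-dialkenyl-1,2-diolates and the anionic oxy-Cope ring expansion of 1,2-divinylcyclohexanols to cyclodecenones. Ring closures: the ten-membered ring by [3,3] ring expansion, then the cyclopentane by a 5-(enolexo)-exo-trig aldol that is at the same time the 7-(enolendo)-exo-trig closure of the cycloheptenone. C3a and C8a are set together in the aldol, where the three-carbon bridge C1–C2–C3 favours a cis ring fusion (hydroxyl and methyl on the same face), as is usual for aldol closures of five-membered rings; C3 is set under thermodynamic control (epimerisable next to the ketone in 12 and through retro-aldol), which should put the isopropyl group on the convex face, cis to both angular groups. The step needs this aldol mode and not the three other transannular modes: the oxy-Cope delivers the enolate regiospecifically at the methyl-bearing carbon C8a, the saturated C3a ketone is the better electrophile, and 13 alone keeps the enone conjugation and has no α-hydrogen for dehydration. Both carbinol stereocentres of 9 are destroyed in the [3,3] shift, so no absolute stereocontrol is possible here and 13 forms as the racemate.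

Step 6
Reactants: 13 rac-(3R,3aS,8aS)-3a-hydroxy-6,8a-dimethyl-3-(propan-2-yl)-2,3,3a,4,5,8a-hexahydroazulen-8(1H)-one
Product: 14 (3R,3aS,8S,8aR)-6,8a-dimethyl-3-(propan-2-yl)-1,2,3,3a,4,5,8,8a-octahydroazulene-3a,8-diol (single enantiomer)
Conditions: (R)-Me-CBS oxazaborolidine [(R)-1-methyl-3,3-diphenyltetrahydro-1H,3H-pyrrolo[1,2-c][1,3,2]oxazaborole] (0.3 equiv), catecholborane (0.6 equiv), toluene, −78 °C, stopped near half conversion; MeOH; H2O
Reagents that add atoms: none
Why: Corey–Bakshi–Shibata reduction used as a kinetic resolution: the oxazaborolidine binds the carbonyl on the side of the small vinylic C7–H and delivers hydride to the face that gives the 8S carbinol, which for the enantiomer shown is the face anti to the angular C8a methyl group that the substrate itself prefers (matched, fast) but for its mirror image is the methyl-shielded face (mismatched, slow), so the step sets C8 with oxygen cis to the methyl group and selects the enantiomeric series of the target, the mirror-image ketol being left unreduced and separated.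

Step 7
Reactants: 14 (3R,3aS,8S,8aR)-6,8a-dimethyl-3-(propan-2-yl)-1,2,3,3a,4,5,8,8a-octahydroazulene-3a,8-diol; 15 4-methoxybenzoyl chloride
Product: 16 (3R,3aS,8S,8aR)-3a-hydroxy-6,8a-dimethyl-3-(propan-2-yl)-1,2,3,3a,4,5,8,8a-octahydroazulen-8-yl 4-methoxybenzoate (CNP0158828.1)
Conditions: 15, 4-(dimethylamino)pyridine, Et3N, CH2Cl2, 0 → 25 °C
Reagents that add atoms: none
Why: Acylation under nucleophilic catalysis (N-acylpyridinium) esterifies the secondary allylic hydroxyl while the hindered tertiary angular hydroxyl stays free; no stereocentre is touched.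

Compound list
1 | 3-methylcyclohex-2-en-1-one | CC1=CC(=O)CCC1 | starting material
2 | sodium 5-methylcyclohexa-1,5-dien-1-olate (not isolated) | CC1=CC([O-])=CCC1.[Na+] | intermediate
3 | 6-hydroxy-3-methylcyclohex-2-en-1-one (racemate) | CC1=CC(=O)C(O)CC1 | intermediate
4 | isopropenylmagnesium bromide | CC(=C)[Mg]Br | starting material
5 | 4-methyl-2-(prop-1-en-2-yl)cyclohex-3-ene-1,2-diol (racemic cis/trans mixture) | CC1=CC(O)(C(C)=C)C(O)CC1 | intermediate
6 | 2-hydroxy-4-methyl-2-(prop-1-en-2-yl)cyclohex-3-en-1-one (racemate) | CC1=CC(O)(C(C)=C)C(=O)CC1 | intermediate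
7 | 2-bromo-3-methylbut-1-ene | CC(C)C(Br)=C | starting material
8 | (3-methylbut-1-en-2-yl)magnesium bromide (not isolated) | CC(C)C(=C)[Mg]Br | intermediate
9 | rac-(1R,2R)-4-methyl-1-(3-methylbut-1-en-2-yl)-2-(prop-1-en-2-yl)cyclohex-3-ene-1,2-diol | CC1=C[C@@](O)(C(C)=C)[C@](O)(C(=C)C(C)C)CC1 | intermediate
10 | dipotassium salt of diol 9 (not isolated) | CC1=C[C@@]([O-])(C(C)=C)[C@]([O-])(C(=C)C(C)C)CC1.[K+].[K+] | intermediate
11 | dipotassium (7Z)-5,8-dimethyl-2-(propan-2-yl)cyclodeca-1,5,7-triene-1,6-bis(olate) (enolate geometries not assigned; not isolated) | C/C1=C/C([O-])=C(C)CCC(C(C)C)=C([O-])CC1.[K+].[K+] | intermediate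
12 | potassium C5–C6 enolate of (7Z)-5,8-dimethyl-2-(propan-2-yl)cyclodec-7-ene-1,6-dione (C2 epimerisable; not isolated) | C/C1=C/C([O-])=C(C)CCC(C(C)C)C(=O)CC1.[K+] | intermediate
13 | rac-(3R,3aS,8aS)-3a-hydroxy-6,8a-dimethyl-3-(propan-2-yl)-2,3,3a,4,5,8a-hexahydroazulen-8(1H)-one | O=C1C=C(C)CC[C@]2(O)[C@@H](C(C)C)CC[C@]12C | intermediate
14 | (3R,3aS,8S,8aR)-6,8a-dimethyl-3-(propan-2-yl)-1,2,3,3a,4,5,8,8a-octahydroazulene-3a,8-diol | O[C@H]1C=C(C)CC[C@]2(O)[C@@H](C(C)C)CC[C@]12C | intermediate
15 | 4-methoxybenzoyl chloride | COc1ccc(C(Cl)=O)cc1 | starting material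
16 | (3R,3aS,8S,8aR)-3a-hydroxy-6,8a-dimethyl-3-(propan-2-yl)-1,2,3,3a,4,5,8,8a-octahydroazulen-8-yl 4-methoxybenzoate | COc1ccc(C(=O)O[C@H]2C=C(C)CC[C@]3(O)[C@@H](C(C)C)CC[C@]23C)cc1 | target

Total step count: 7. Longest linear sequence: 7 steps (1 → 16).

Steps most likely to fail

Step 5. After the [3,3] shift, proton transfer may scramble the enolates, so the ring could close through another transannular aldol mode (the C3 enolate onto the enone carbonyl, or closure through the C4 methylene followed by dehydration). The aldolate may also revert to the open ten-membered diketone, the trans-fused ketol may form, or a competing [3,3] shift through the ring alkene may intervene. The fallback locks the regiochemistry and runs stepwise; it sets out from 6. The tertiary hydroxyl is capped (ClCH2OCH3, i-Pr2NEt) as the methoxymethyl ether 2-(methoxymethoxy)-4-methyl-2-(prop-1-en-2-yl)cyclohex-3-en-1-one F1. Chelation-controlled addition of 8/CeCl3 should give the mono-protected trans-dialkenyl alcohol F2. KH/18-crown-6 then effects the mono-anionic oxy-Cope ring expansion to the ten-membered potassium enolate F3, in which C8 is masked as a dienol ether, and AcOH gives the keto dienol ether F4. TiCl4 in CH2Cl2 at −78 °C triggers a transannular Mukaiyama-type aldol in which the only nucleophile is the dienol ether carbon C8a and the only electrophile the C3a ketone; the methoxymethyl group is lost from the oxocarbenium ion on work-up. The fallback comes back to the route at 13.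

Step 6. Too small a rate difference between the two enantiomers, or an uncatalysed reduction directed by the free tertiary hydroxyl, would erode the enantiomeric purity; if the enone arm rather than the quaternary carbon acts as the large group, the sense of induction would also invert. The fallback is a classical resolution through covalent diastereomers; it sets out from 13. Luche reduction (NaBH4, CeCl3·7H2O, MeOH, −40 °C; hydride anti to the angular methyl group) should give the racemic form of diol 14, F5. Acylation with (S)-MTPA chloride and 4-(dimethylamino)pyridine gives two diastereomeric (R)-MTPA esters: F6, derived from 14, and F7, derived from its mirror image. These are separated by chromatography, LiAlH4 cleaves F6, and the fallback comes back to the route at 14.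

Step 4. The hindered, basic alkenylmetal may enolise the ketone instead of adding, and the metal alkoxide of 6 may undergo an α-ketol shift that exchanges the carbinol and carbonyl carbons. The fallback avoids a free alkoxide; it sets out from 6. Silylation (Et3SiOSO2CF3, 2,6-lutidine) gives the triethylsilyl ether F8. Addition of 8/CeCl3 at −78 °C, now under non-chelation (Felkin–Anh) control, should give the silyl-protected cis-dialkenyl alcohol F9, and Bu4NF gives the cis-diol F10, the diastereomer of 9. F10 is taken through the conditions of step 5 in place of 9: its dipotassium diolate F11 rearranges through a boat-like transition state, and the fallback comes back to the route at bis-enolate 11.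

Further compounds
F1 | step 5 | 2-(methoxymethoxy)-4-methyl-2-(prop-1-en-2-yl)cyclohex-3-en-1-one (racemate) | COCOC1(C(C)=C)C=C(C)CCC1=O
F2 | step 5 | rac-(1R,2R)-2-(methoxymethoxy)-4-methyl-1-(3-methylbut-1-en-2-yl)-2-(prop-1-en-2-yl)cyclohex-3-en-1-ol | CC1=C[C@@](OCOC)(C(C)=C)[C@](O)(C(=C)C(C)C)CC1
F3 | step 5 | potassium (7Z)-6-(methoxymethoxy)-5,8-dimethyl-2-(propan-2-yl)cyclodeca-1,5,7-trien-1-olate | C/C1=C/C(OCOC)=C(C)CCC(C(C)C)=C([O-])CC1.[K+]
F4 | step 5 | (7Z)-6-(methoxymethoxy)-5,8-dimethyl-2-(propan-2-yl)cyclodeca-5,7-dien-1-one (racemate) | C/C1=C/C(OCOC)=C(C)CCC(C(C)C)C(=O)CC1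
F5 | step 6 | racemic form of diol 14, rac-(3R,3aS,8S,8aR)-6,8a-dimethyl-3-(propan-2-yl)-1,2,3,3a,4,5,8,8a-octahydroazulene-3a,8-diol | O[C@H]1C=C(C)CC[C@]2(O)[C@@H](C(C)C)CC[C@]12C
F6 | step 6 | (R)-MTPA ester of 14 at the C8 oxygen | CO[C@](C(F)(F)F)(c1ccccc1)C(=O)O[C@H]1C=C(C)CC[C@]2(O)[C@@H](C(C)C)CC[C@]12C
F7 | step 6 | (R)-MTPA ester of the mirror image of 14 at the C8 oxygen | CO[C@](C(F)(F)F)(c1ccccc1)C(=O)O[C@@H]1C=C(C)CC[C@@]2(O)[C@H](C(C)C)CC[C@@]12C
F8 | step 4 | 4-methyl-2-(prop-1-en-2-yl)-2-[(triethylsilyl)oxy]cyclohex-3-en-1-one (racemate) | CC[Si](CC)(CC)OC1(C(C)=C)C=C(C)CCC1=O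
F9 | step 4 | rac-(1S,2R)-4-methyl-1-(3-methylbut-1-en-2-yl)-2-(prop-1-en-2-yl)-2-[(triethylsilyl)oxy]cyclohex-3-en-1-ol | CC1=C[C@@](O[Si](CC)(CC)CC)(C(C)=C)[C@@](O)(C(=C)C(C)C)CC1
F10 | step 4 | rac-(1S,2R)-4-methyl-1-(3-methylbut-1-en-2-yl)-2-(prop-1-en-2-yl)cyclohex-3-ene-1,2-diol (cis-diol) | CC1=C[C@@](O)(C(C)=C)[C@@](O)(C(=C)C(C)C)CC1
F11 | step 4 | dipotassium salt of cis-diol F10 | CC1=C[C@@]([O-])(C(C)=C)[C@@]([O-])(C(=C)C(C)C)CC1.[K+].[K+]
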